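**Retrosynthetic overview**
- Feature: C8 (α-oxygen, β-methyl C17) and the C9 arm C11–C12–C13 fold into a δ-lactone (O8–C13) on the trans A/B decalin. That lactone ring is ring C of a 13-oxopodocarpane in which oxygen holds the ring place of C14 and C14 has become the C8 methyl.
- Key disconnection: O8–C13 is made and C13–C14 is broken in one photochemical event (Norrish type I cleavage, ketene, capture by the 8α-hydroxyl) from the cis-B/C 8α-hydroxy-13-ketone.
- The ketol comes from the 13-oxo-8(14)-ene by α-face nucleophilic epoxidation and SmI2 opening. The enone comes from neoabietic acid by ozonolysis of C13=C15.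
- Rings A, B, C and C4, C5, C9, C10 are bought and C8 is set by the epoxidation. The lactone is the only ring formed, and it is reopened at the end (C13 benzyl ester, C8 acetate, hydrogenolysis).
- C18 travels as a benzyl ester, because C18 alkyl esters of this series resist saponification.

Key step: step 5

Assumption: natural (+)-neoabietic acid (abieta-8(14),13(15)-dien-18-oic acid) is taken as a purchasable resin acid with the C4, C5, C10 configuration of dehydroabietic acid and 9α-H; abietane/labdane numbering is used throughout (C18 = 4α-carboxyl, C19 = 4β-methyl, C20 = 10β-methyl, C17 = 8β-methyl).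

**Step 1**
Reactants: 1 neoabietic acid; 2 benzyl bromide
Product: 3 benzyl neoabietate (benzyl abieta-8(14),13(15)-dien-18-oate)
Conditions: BnBr, K2CO3, DMF, rt
Reagents that add atoms: benzyl bromide, BrCc1ccccc1
Why: Carboxylate O-alkylation (SN2 at benzyl bromide) avoids the hindered C18 carbonyl, keeps the acid-labile diene under basic conditions, touches no stereocentre and installs an ester that later leaves by hydrogenolysis instead of a forcing saponification.

**Step 2**
Reactants: 3 benzyl neoabietate
Product: 5 benzyl 13-oxopodocarp-8(14)-en-18-oate (5α-H; 9α-H; 10β-methyl), via primary ozonide 4 (not isolated)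
Conditions: O3 (1.0 equiv, Sudan Red 7B end point), CH2Cl2–MeOH, −78 °C; Me2S, −78 °C → rt
Reagents that add atoms: ozone, [O-][O+]=O
Why: Ozonolysis with one equivalent of ozone takes the most electron-rich, tetrasubstituted exocyclic C13=C15 bond by 1,3-dipolar cycloaddition, and the resulting enone is deactivated toward more ozone, so cycloreversion and Me2S reduction should leave the C13 ketone and acetone with 9α-H untouched.

**Step 3**
Reactants: 5 benzyl 13-oxopodocarp-8(14)-en-18-oate
Product: 6 benzyl 8α,14α-epoxy-13-oxopodocarpan-18-oate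
Conditions: 30% H2O2, aq NaOH (cat.), MeOH, 0 °C → rt
Reagents that add atoms: hydrogen peroxide, OO
Why: Weitz–Scheffer nucleophilic epoxidation, in which hydroperoxide adds to C8 from the α face because the β face is screened by the syn-axial C20 methyl, and the enolate closes on the O–O bond on the same face, which sets C8 (α-O, hence cis B/C) and C14 while the hindered C18 ester is left alone.

**Step 4**
Reactants: 6 benzyl 8α,14α-epoxy-13-oxopodocarpan-18-oate
Product: 7 benzyl 8α-hydroxy-13-oxopodocarpan-18-oate (C14 β on C8; 9α-H; cis B/C fusion)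
Conditions: SmI2 (2.2 equiv), THF–MeOH, −78 °C; pH 7 buffer
Reagents that add atoms: none
Why: Samarium diiodide reduction of an α,β-epoxy ketone, in which two electron transfers through the ketyl break only the C14–O bond next to the carbonyl and methanol protonates the enolate, so the C8–O bond keeps its α configuration and the cold, neutral conditions hold back β-elimination and retro-aldol opening.

**Step 5**
Reactants: 7 benzyl 8α-hydroxy-13-oxopodocarpan-18-oate
Product: 10 benzyl 14,15,16-trinorlabdan-13,8α-olid-18-oate (8β-methyl; 9α-H), via acyl–alkyl biradical 8 (not isolated), via hydroxy ketene 9 (not isolated)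
Conditions: hν (300 nm lamps, Pyrex), dry degassed MeCN (5 mM), Ar, 20 °C
Reagents that add atoms: none
Why: Proposed new method: n→π* excitation of the C13 ketone and α-cleavage of C13–C14 (Norrish type I) give biradical 8, in which the C14 radical, held gauche to the C9 arm on ring B, takes a C12 hydrogen by 1,5-transfer through a six-membered transition state and thereby becomes the 8β-methyl while C12=C13=O becomes ketene 9. The 8α-hydroxyl then adds to the sp ketene carbon in the ketene plane (6-exo-dig, since the C=O π bond that is broken lies outside the new ring), and a proton shift completes the δ-lactone ring O8–C8–C9–C11–C12–C13. The closest known reaction type is the photolysis of cyclohexanones and hydroxyalkyl cycloalkanones to ketenes that an external or tethered alcohol captures, and what has not been shown is a ring β-hydroxyl as the trap on an α-unsubstituted ketone, which turns the cleavage into an exchange of a ring CH2 for oxygen. No stereocentre is created, because no bond to C8 or C9 breaks, so 8α-O/8β-C and 9α-H pass unchanged from 7 into 10. The step needs cleavage on the C14 side rather than the C12 side, and since both give primary radicals the bias is modest: C14-side cleavage leaves only a CH2 in the axial site syn to C20 whereas C12-side cleavage leaves the whole CH2–C=O arm there, and what the substrate does secure is the fate of biradical 8, which has no hydrogen on quaternary C8 (no enal channel) and can only reclose to 7 or go on to 9, whose capture by the neighbouring hydroxyl is irreversible. Dry degassed MeCN (no external nucleophile, poor hydrogen donor), λ ≥ 300 nm (benzyl ester and lactone transparent) and neutral conditions at 20 °C hold back photoreduction, ketene solvolysis and thermal retro-aldol cleavage.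

**Step 6**
Reactants: 10 benzyl 14,15,16-trinorlabdan-13,8α-olid-18-oate; 2 benzyl bromide
Product: 12 dibenzyl 8α-hydroxy-14,15,16-trinorlabdane-13,18-dioate, via potassium carboxylate 11 (not isolated)
Conditions: KOH (1.05 equiv), dioxane–H2O, 50 °C; evaporate, PhMe azeotrope; BnBr, DMF, rt
Reagents that add atoms: potassium hydroxide, [K+].[OH-]; benzyl bromide, BrCc1ccccc1
Why: Lactone saponification by acyl–oxygen cleavage followed by SN2 alkylation of the dry carboxylate never passes through the free δ-hydroxy acid that would relactonise, one equivalent of hydroxide spares the hindered C18 ester, and the C8–O bond with its configuration is not touched.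

**Step 7**
Reactants: 12 dibenzyl 8α-hydroxy-14,15,16-trinorlabdane-13,18-dioate; 13 acetyl chloride
Product: 14 dibenzyl 8α-acetoxy-14,15,16-trinorlabdane-13,18-dioate
Conditions: AcCl (5 equiv), PhNMe2 (6 equiv), CH2Cl2, 0 °C → rt
Reagents that add atoms: acetyl chloride, CC(Cl)=O
Why: O-acylation of a hindered tertiary alcohol with acetyl chloride buffered by N,N-dimethylaniline, the usual conditions for labdane 8α-ols, takes place at oxygen with C8 unchanged and should outrun dehydration and relactonisation in the nearly neutral medium.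

**Step 8**
Reactants: 14 dibenzyl 8α-acetoxy-14,15,16-trinorlabdane-13,18-dioate
Product: 15 8α-acetoxy-14,15,16-trinorlabdane-13,18-dioic acid (CNP0196050.1)
Conditions: H2 (1 atm), 10% Pd/C, EtOAc, rt
Reagents that add atoms: none
Why: Catalytic hydrogenolysis cleaves both benzylic C–O bonds under neutral conditions and leaves the tertiary acetate and all five stereocentres untouched, so the diacid is freed without any hydrolytic step.

**Compound list**
1 | neoabietic acid (abieta-8(14),13(15)-dien-18-oic acid; 5α-H, 9α-H, 10β-methyl, 4α-CO2H) | CC(C)=C1C=C2CC[C@@H]3[C@](C)(CCC[C@@]3(C)C(=O)O)[C@H]2CC1 | starting material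
2 | benzyl bromide | BrCc1ccccc1 | starting material
3 | benzyl neoabietate | CC(C)=C1C=C2CC[C@@H]3[C@](C)(CCC[C@@]3(C)C(=O)OCc4ccccc4)[C@H]2CC1 | intermediate
4 | primary ozonide of 3 at C13=C15 (spiro-1,2,3-trioxolane; C13 configuration not defined and lost on collapse; not isolated) | CC1(C)OOOC12C=C3CC[C@@H]4[C@](C)(CCC[C@@]4(C)C(=O)OCc5ccccc5)[C@H]3CC2 | intermediate
5 | benzyl 13-oxopodocarp-8(14)-en-18-oate | O=C1C=C2CC[C@@H]3[C@](C)(CCC[C@@]3(C)C(=O)OCc4ccccc4)[C@H]2CC1 | intermediate
6 | benzyl 8α,14α-epoxy-13-oxopodocarpan-18-oate | O=C1[C@@H]2O[C@@]23CC[C@@H]4[C@](C)(CCC[C@@]4(C)C(=O)OCc5ccccc5)[C@H]3CC1 | intermediate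
7 | benzyl 8α-hydroxy-13-oxopodocarpan-18-oate (cis B/C, C14 β on C8, 9α-H) | O[C@]1(CC(=O)CC3)CC[C@@H]2[C@](C)(CCC[C@@]2(C)C(=O)OCc4ccccc4)[C@H]13 | intermediate
8 | acyl–alkyl biradical (C14 primary radical on C8, C13 acyl radical; not isolated) | O[C@]1([CH2])CC[C@@H]2[C@](C)(CCC[C@@]2(C)C(=O)OCc3ccccc3)[C@H]1CC[C]=O | intermediate
9 | hydroxy ketene (8α-OH, 8β-methyl, C12=C13=O; not isolated) | O[C@]1(C)CC[C@@H]2[C@](C)(CCC[C@@]2(C)C(=O)OCc3ccccc3)[C@H]1CC=C=O | intermediate
10 | benzyl 14,15,16-trinorlabdan-13,8α-olid-18-oate | O=C3O[C@]1(C)CC[C@@H]2[C@](C)(CCC[C@@]2(C)C(=O)OCc4ccccc4)[C@H]1CC3 | intermediate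
11 | potassium 18-benzyl 8α-hydroxy-14,15,16-trinorlabdane-13,18-dioate (not isolated) | O[C@]1(C)CC[C@@H]2[C@](C)(CCC[C@@]2(C)C(=O)OCc3ccccc3)[C@H]1CCC(=O)[O-].[K+] | intermediate
12 | dibenzyl 8α-hydroxy-14,15,16-trinorlabdane-13,18-dioate | O[C@]1(C)CC[C@@H]2[C@](C)(CCC[C@@]2(C)C(=O)OCc3ccccc3)[C@H]1CCC(=O)OCc4ccccc4 | intermediate
13 | acetyl chloride | CC(Cl)=O | starting material
14 | dibenzyl 8α-acetoxy-14,15,16-trinorlabdane-13,18-dioate | CC(=O)O[C@]1(C)CC[C@@H]2[C@](C)(CCC[C@@]2(C)C(=O)OCc3ccccc3)[C@H]1CCC(=O)OCc4ccccc4 | intermediate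
15 | 8α-acetoxy-14,15,16-trinorlabdane-13,18-dioic acid (CNP0196050.1) | CC(=O)O[C@]1(C)CC[C@@H]2[C@](C)(CCC[C@@]2(C)C(=O)O)[C@H]1CCC(=O)O | target

**Total step count:** 8. **Longest linear sequence:** 8 (steps 1–8 from neoabietic acid).

**Steps most likely to fail**

**1. Step 5 (new method).**
- Risk: the excited ketone may cleave on the C12 side as readily as on the C14 side, since both bonds lead to primary radicals. That branch drains material by hydrogen transfer to an open-chain unsaturated aldehyde or to a ketene out of reach of the hydroxyl. Reclosure of the wanted biradical may also slow net conversion enough for retro-aldol opening of ring C to compete.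
- Fallback (known chemistry): it sets out from 5 and comes back at 10.
- Ozonolysis of the enone C8=C14 bond with oxidative work-up (O3, CH2Cl2–MeOH, −78 °C; then H2O2) excises C14 and gives the 8-oxo acid F1.
- Wittig methylenation (Ph3PCH3Br, KOtBu, 3 equiv, THF), with the equatorial C9 arm as the stable epimer, gives the 8(17)-ene acid F2.
- Mukaiyama hydration (Mn(dpm)3 cat., PhSiH3, O2, i-PrOH) should bring oxygen to the C8 radical from the α face, away from C20, to give the 8α-hydroxy acid F3.
- F3 closes to 10 with catalytic PPTS in warm toluene.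

**2. Step 7.**
- Risk: acylation of the hindered tertiary hydroxyl may be slower than its attack on the C13 benzyl ester (relactonisation with loss of benzyl alcohol), or slower than acid-induced loss of water toward C7 or C17.
- Fallback: it sets out from 10 and comes back at 15, and it removes the electrophilic C13 carbonyl while the hydroxyl is free.
- LiBH4 (THF, 0 °C → rt) should reduce the lactone and spare the hindered C18 ester, giving the 8α,13-diol F4.
- AcCl/PhNMe2 acetylates the primary and then the tertiary hydroxyl to give the diacetate F5.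
- K2CO3/MeOH removes only the primary acetate to give the 8α-acetoxy 13-alcohol F6.
- TEMPO/PhI(OAc)2 in MeCN–H2O gives the 8α-acetoxy 13-acid F7.
- Hydrogenolysis (H2, Pd/C) of the C18 benzyl ester gives 15.

**3. Step 4.**
- Risk: the tertiary aldol unit may be lost during reduction or work-up, either by β-elimination back to the conjugated enone or by retro-aldol opening. Further reduction of the ketone is also possible.
- Fallback: it sets out from 5 and comes back at 7 without an epoxide.
- Copper-catalysed conjugate borylation (B2pin2, CuCl, NaOtBu, DPEphos, MeOH, THF, rt) should add boron to C8 from the α face, for the same steric reason as in step 3, to give the 8α-boronate F8.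
- Oxidation with NaBO3·4H2O (THF–H2O, rt) replaces boron by hydroxyl with retention to give 7.

**Further compounds**
F1 | step 5 | 8-oxo acid (18-benzyl hydrogen 8-oxo-14,15,16,17-tetranorlabdane-13,18-dioate) | O=C1CC[C@@H]2[C@](C)(CCC[C@@]2(C)C(=O)OCc3ccccc3)[C@H]1CCC(=O)O
F2 | step 5 | 8(17)-ene acid (18-benzyl hydrogen 14,15,16-trinorlabd-8(17)-ene-13,18-dioate) | C=C1CC[C@@H]2[C@](C)(CCC[C@@]2(C)C(=O)OCc3ccccc3)[C@H]1CCC(=O)O
F3 | step 5 | 8α-hydroxy acid (18-benzyl hydrogen 8α-hydroxy-14,15,16-trinorlabdane-13,18-dioate) | O[C@]1(C)CC[C@@H]2[C@](C)(CCC[C@@]2(C)C(=O)OCc3ccccc3)[C@H]1CCC(=O)O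
F4 | step 7 | 8α,13-diol (benzyl 8α,13-dihydroxy-14,15,16-trinorlabdan-18-oate) | O[C@]1(C)CC[C@@H]2[C@](C)(CCC[C@@]2(C)C(=O)OCc3ccccc3)[C@H]1CCCO
F5 | step 7 | diacetate (benzyl 8α,13-diacetoxy-14,15,16-trinorlabdan-18-oate) | CC(=O)O[C@]1(C)CC[C@@H]2[C@](C)(CCC[C@@]2(C)C(=O)OCc3ccccc3)[C@H]1CCCOC(C)=O
F6 | step 7 | 8α-acetoxy 13-alcohol (benzyl 8α-acetoxy-13-hydroxy-14,15,16-trinorlabdan-18-oate) | CC(=O)O[C@]1(C)CC[C@@H]2[C@](C)(CCC[C@@]2(C)C(=O)OCc3ccccc3)[C@H]1CCCO
F7 | step 7 | 8α-acetoxy 13-acid (18-benzyl hydrogen 8α-acetoxy-14,15,16-trinorlabdane-13,18-dioate) | CC(=O)O[C@]1(C)CC[C@@H]2[C@](C)(CCC[C@@]2(C)C(=O)OCc3ccccc3)[C@H]1CCC(=O)O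
F8 | step 4 | 8α-boronate (benzyl 13-oxo-8α-(4,4,5,5-tetramethyl-1,3,2-dioxaborolan-2-yl)podocarpan-18-oate) | CC1(C)OB(OC1(C)C)[C@]2(CC(=O)CC4)CC[C@@H]3[C@](C)(CCC[C@@]3(C)C(=O)OCc5ccccc5)[C@H]24
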